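The two ring C–OAc bonds are disconnected together. Numbering the cyclopentene ring C1 (quaternary carbinol carbon), C2 and C5 (acetoxy carbons) and C3=C4 (alkene), with C1' the side-chain ketone carbon, C2 and C5 are the termini of a C2=C3–C4=C5 diene in the five-membered ring, and the acetates are cis to each other and trans to the C1 oxygen; this is the feature the key step exploits. One palladium-catalysed cis-1,4-diacetoxylation forms both C–O bonds, shifts the alkene to C3=C4 and fixes all three ring stereocentres. Its precursor is a spiro-fused cyclopentadiene whose C1 and C1' oxygens are tied up as an acetonide.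

Key step: step 6

Assumption: racemic methyl 2-hydroxydodecanoate is taken as purchased (Fischer esterification of the commercial acid supplies it otherwise); the target is a meso compound (acetates cis to each other, trans to the C1 hydroxyl), so all chiral intermediates are racemic and one enantiomer is drawn.

Step 1
Reactants: 1 methyl 2-hydroxydodecanoate (racemic); 2 allylmagnesium bromide
Product: 4 4-(prop-2-en-1-yl)pentadec-1-ene-4,5-diol (racemic), via 5-hydroxypentadec-1-en-4-one 3 (not isolated)
Conditions: CH2=CHCH2MgBr (3.5 equiv), Et2O, 0 °C to rt; then aq NH4Cl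
Reagents that add atoms: allylmagnesium bromide, C=CC[Mg]Br
Why: Double Grignard addition to an ester, in which the first equivalent deprotonates the hydroxyl and two allyl groups then add through the more electrophilic ketone 3, should give the tertiary carbinol; its two new substituents are identical, so no stereocentre is created and the existing one is untouched.

Step 2
Reactants: 4 4-(prop-2-en-1-yl)pentadec-1-ene-4,5-diol; 5 2,2-dimethoxypropane
Product: 6 4-decyl-2,2-dimethyl-5,5-di(prop-2-en-1-yl)-1,3-dioxolane (racemic)
Conditions: Me2C(OMe)2 (3 equiv), p-TsOH·H2O (2 mol %), acetone, rt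
Reagents that add atoms: 2,2-dimethoxypropane, COC(C)(C)OC
Why: Acid-catalysed transketalisation (acetonide formation) of the 1,2-diol is driven by loss of methanol and by closure of the five-membered dioxolane, and it affects no stereocentre.

Step 3
Reactants: 6 4-decyl-2,2-dimethyl-5,5-di(prop-2-en-1-yl)-1,3-dioxolane
Product: 7 4-decyl-2,2-dimethyl-1,3-dioxaspiro[4.4]non-7-ene (racemic)
Conditions: second-generation Grubbs catalyst RuCl2(=CHPh)(PCy3)(H2IMes) (1 mol %), CH2Cl2 (0.02 M), 40 °C
Reagents that add atoms: none
Why: Ring-closing metathesis of the gem-diallyl unit, helped by the Thorpe–Ingold effect of the fully substituted dioxolane carbon and driven by loss of ethene, should close the cyclopentene without touching the ketal or creating a stereocentre.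

Step 4
Reactants: 7 4-decyl-2,2-dimethyl-1,3-dioxaspiro[4.4]non-7-ene; 8 bromine
Product: 9 trans-7,8-dibromo-4-decyl-2,2-dimethyl-1,3-dioxaspiro[4.4]nonane (both trans diastereomers relative to the decyl-bearing carbon, one drawn)
Conditions: Br2 (1.05 equiv), NaHCO3 (solid), CH2Cl2, −78 °C
Reagents that add atoms: bromine, BrBr
Why: Electrophilic bromination through a bromonium ion that bromide opens anti should give the trans-dibromide, the cold buffered medium keeping the ketal intact and out of the reaction; the two bromine-bearing stereocentres are removed again in step 5, so the diastereomer mixture is of no consequence.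

Step 5
Reactants: 9 trans-7,8-dibromo-4-decyl-2,2-dimethyl-1,3-dioxaspiro[4.4]nonane
Product: 11 4-decyl-2,2-dimethyl-1,3-dioxaspiro[4.4]nona-6,8-diene (racemic), via allylic bromide 10 (not isolated)
Conditions: KOtBu (3 equiv), THF, 0 °C; cold pentane/water work-up, short silica plug, solution used at once
Reagents that add atoms: none
Why: Two consecutive anti-periplanar E2 dehydrobrominations with a hindered base, each bromide finding its anti hydrogen on the neighbouring CH2 group, should pass through allylic bromide 10 to the conjugated diene, which the fully substituted spiro carbon protects from hydrogen shifts.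

Step 6
Reactants: 11 4-decyl-2,2-dimethyl-1,3-dioxaspiro[4.4]nona-6,8-diene; 12 acetic acid
Product: 14 4-decyl-2,2-dimethyl-1,3-dioxaspiro[4.4]non-7-ene-6,9-diyl diacetate (racemic; acetates mutually cis on the face of the decyl-bearing carbon), via π-allylpalladium chloride complex 13 (not isolated)
Conditions: Pd(OAc)2 (5 mol %), LiCl (20 mol %), LiOAc (3 equiv), benzoquinone (10 mol %), MnO2 (1.3 equiv), AcOH, 25 °C; 11 in pentane added over 8 h
Reagents that add atoms: acetic acid, CC(=O)O; lithium acetate, [Li+].CC(=O)[O-]
Why: Divalent palladium is expected to take the diene face that carries only the bare dioxolane oxygen O1, the less hindered face and the one that electrophiles and cycloaddition partners favour in 5-oxygenated cyclopentadienes, so external attack of acetate on C2, opposite the metal, produces the π-allyl complex 13 spanning C3–C5; because chloride occupies the site from which coordinated acetate would otherwise migrate, C5 is likewise attacked externally, and the zerovalent palladium released is reoxidised by benzoquinone, which MnO2 regenerates. The closest known reaction type is the palladium-catalysed, chloride-assisted cis-1,4-diacetoxylation of cyclic 1,3-dienes with a quinone oxidant. No ring is closed; two C–O bonds form and the alkene moves to C3=C4. C2 and C5 are each set by attack anti to palladium and the configuration of C1 follows from the facial choice, so both acetates end up on the C1' face, cis to each other and trans to O1. The step needs facial selectivity, 1,4- over 1,2-addition and cis over trans addition: the spiro dioxolane (oxygen on one face, the decyl-bearing carbon on the other) should secure the first, attack at the allyl terminus remote from the first acetoxy group the second and chloride the third. The quinone is kept catalytic and the diene is added slowly because this diene is a reactive Diels–Alder partner.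

Step 7
Reactants: 14 4-decyl-2,2-dimethyl-1,3-dioxaspiro[4.4]non-7-ene-6,9-diyl diacetate
Product: 15 1-hydroxy-1-(1-hydroxyundecyl)cyclopent-3-ene-2,5-diyl diacetate (racemic; acetates cis, trans to the C1 hydroxyl)
Conditions: AcOH/H2O (4:1), 45 °C
Reagents that add atoms: none
Why: Acid-catalysed ketal hydrolysis should release acetone and the 1,2-diol, while the acetates, which need stronger acid or base to cleave, and all four stereocentres stay as they are.

Step 8
Reactants: 15 1-hydroxy-1-(1-hydroxyundecyl)cyclopent-3-ene-2,5-diyl diacetate
Product: 16 1-hydroxy-1-undecanoylcyclopent-3-ene-2,5-diyl diacetate (meso; acetates cis, trans to the C1 hydroxyl), the target CNP0208983.3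
Conditions: IBX (1.5 equiv), DMSO, rt
Reagents that add atoms: none
Why: IBX oxidation of the secondary alcohol of a 1,2-diol should give the α-hydroxy ketone without glycol cleavage and leave the tertiary hydroxyl and the esters untouched; the C1' stereocentre disappears, so the racemic diol converges on the meso target.

Compound list
1 | methyl 2-hydroxydodecanoate (racemic, one enantiomer drawn) | CCCCCCCCCC[C@H](O)C(=O)OC | starting material
2 | allylmagnesium bromide | C=CC[Mg]Br | starting material
3 | 5-hydroxypentadec-1-en-4-one (present as its bromomagnesium alkoxide) | CCCCCCCCCC[C@H](O)C(=O)CC=C | intermediate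
4 | 4-(prop-2-en-1-yl)pentadec-1-ene-4,5-diol (racemic) | CCCCCCCCCC[C@H](O)C(O)(CC=C)CC=C | intermediate
5 | 2,2-dimethoxypropane | COC(C)(C)OC | starting material
6 | 4-decyl-2,2-dimethyl-5,5-di(prop-2-en-1-yl)-1,3-dioxolane (racemic) | CCCCCCCCCC[C@H]1C(CC=C)(CC=C)OC(C)(C)O1 | intermediate
7 | 4-decyl-2,2-dimethyl-1,3-dioxaspiro[4.4]non-7-ene (racemic) | CCCCCCCCCC[C@H]1C2(CC=CC2)OC(C)(C)O1 | intermediate
8 | bromine | BrBr | starting material
9 | trans-7,8-dibromo-4-decyl-2,2-dimethyl-1,3-dioxaspiro[4.4]nonane (two trans diastereomers, one drawn) | CCCCCCCCCC[C@H]1C2(C[C@@H](Br)[C@H](Br)C2)OC(C)(C)O1 | intermediate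
10 | 8-bromo-4-decyl-2,2-dimethyl-1,3-dioxaspiro[4.4]non-6-ene (mixture of diastereomers) | CCCCCCCCCC[C@H]1C2(C=CC(Br)C2)OC(C)(C)O1 | intermediate
11 | 4-decyl-2,2-dimethyl-1,3-dioxaspiro[4.4]nona-6,8-diene (racemic) | CCCCCCCCCC[C@H]2C1(OC(C)(C)O2)C=CC=C1 | intermediate
12 | acetic acid | CC(=O)O | starting material
13 | π-allylpalladium chloride complex over C3–C5 with the first acetate at C2 (drawn as the C5-bound σ-form, palladium on the O1 face) | CCCCCCCCCC[C@H]2[C@@]1(OC(C)(C)O2)[C@@H](OC(C)=O)C=C[C@@H]1[Pd]Cl | intermediate
14 | 4-decyl-2,2-dimethyl-1,3-dioxaspiro[4.4]non-7-ene-6,9-diyl diacetate (racemic; acetates cis, on the face of the decyl-bearing carbon, trans to O1) | CCCCCCCCCC[C@H]2[C@@]1(OC(C)(C)O2)[C@@H](OC(C)=O)C=C[C@H]1OC(C)=O | intermediate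
15 | 1-hydroxy-1-(1-hydroxyundecyl)cyclopent-3-ene-2,5-diyl diacetate (racemic; acetates cis, trans to the C1 hydroxyl) | CCCCCCCCCC[C@H](O)[C@@]1(O)[C@@H](OC(C)=O)C=C[C@H]1OC(C)=O | intermediate
16 | 1-hydroxy-1-undecanoylcyclopent-3-ene-2,5-diyl diacetate (meso; acetates cis, trans to the C1 hydroxyl) | CCCCCCCCCCC(=O)[C@@]1(O)[C@@H](OC(C)=O)C=C[C@H]1OC(C)=O | target

Total step count: 8. Longest linear sequence: 8 steps (1 to 16).

Steps most likely to fail

Step 6. The diene may be lost to [4+2] dimerisation or to cycloaddition with the quinone before palladium engages it. Palladium may also discriminate poorly between the two diene faces. The second acetate may arrive slowly at C5, which lies next to the quaternary centre and under the decyl chain, so that 1,2-addition intervenes. The fallback sets out from diene 11. Sensitised photooxygenation (O2, tetraphenylporphyrin, hν, CH2Cl2, −78 °C) should give the spiro endoperoxide F1, which thiourea reduces in the same flask to the cis-enediol F2. The face taken by singlet oxygen does not matter, because Dess–Martin periodinane then converts both carbinols into the ene-dione F3. Reduction of both carbonyls with iBu2AlH (CH2Cl2, −78 °C), with hydride arriving from the open face of the dioxolane oxygen, should give the cis-diol F4 carrying both hydroxyls on the C1' face. Ac2O/pyridine/DMAP brings the route back at 14. Stereocontrol is thereby moved from metal–diene face selection to steric approach control on a ketone.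

Step 5. Substitution by the alkoxide at the allylic bromide stage may compete with elimination, and the diene may dimerise while it is being generated and handled in strongly basic medium. The fallback sets out from cyclopentene 7. mCPBA (CH2Cl2, 0 °C) should give the epoxide F5, LiNEt2 (Et2O, 0 °C to reflux) should isomerise it to the allylic alcohol F6, and Burgess dehydration (benzene, 50 °C) brings the route back at diene 11. This path is neutral in its last step and uses no halide leaving group.

Step 7. Prolonged aqueous acid may move an acetyl group from C2 or C5 to the newly freed C1' hydroxyl, or solvolyse the allylic acetates, before the hindered ketal is fully cleaved. The fallback sets out from 14. Me3SiOTf/iPr2NEt (CH2Cl2, −78 to 0 °C) should open the acetonide under buffered aprotic conditions to the silyl ether/isopropenyl ether F7. Its two labile groups should hydrolyse quickly in PPTS/wet THF at room temperature, which brings the route back at diol 15.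

Further compounds
F1 | step 6 | 5'-decyl-2',2'-dimethylspiro[2,3-dioxabicyclo[2.2.1]hept-5-ene-7,4'-[1,3]dioxolane] (peroxide bridge drawn on the face of the dioxolane oxygen) | CCCCCCCCCC[C@H]2[C@@]1(OC(C)(C)O2)[C@H]3C=C[C@@H]1OO3
F2 | step 6 | 4-decyl-2,2-dimethyl-1,3-dioxaspiro[4.4]non-7-ene-6,9-diol (hydroxyls cis, drawn on the face of O1) | CCCCCCCCCC[C@H]2[C@@]1(OC(C)(C)O2)[C@H](O)C=C[C@@H]1O
F3 | step 6 | 4-decyl-2,2-dimethyl-1,3-dioxaspiro[4.4]non-7-ene-6,9-dione | CCCCCCCCCC[C@H]2C1(OC(C)(C)O2)C(=O)C=CC1=O
F4 | step 6 | 4-decyl-2,2-dimethyl-1,3-dioxaspiro[4.4]non-7-ene-6,9-diol (hydroxyls cis, on the face of the decyl-bearing carbon) | CCCCCCCCCC[C@H]2[C@@]1(OC(C)(C)O2)[C@@H](O)C=C[C@H]1O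
F5 | step 5 | 5'-decyl-2',2'-dimethylspiro[6-oxabicyclo[3.1.0]hexane-3,4'-[1,3]dioxolane] (mixture of epoxide faces) | CCCCCCCCCC[C@H]1C2(CC3OC3C2)OC(C)(C)O1
F6 | step 5 | 4-decyl-2,2-dimethyl-1,3-dioxaspiro[4.4]non-6-en-8-ol (mixture of diastereomers) | CCCCCCCCCC[C@H]1C2(C=CC(O)C2)OC(C)(C)O1
F7 | step 7 | 1-(prop-1-en-2-yloxy)-1-[1-(trimethylsilyloxy)undecyl]cyclopent-3-ene-2,5-diyl diacetate (acetates cis, trans to the C1 oxygen) | CCCCCCCCCC[C@H](O[Si](C)(C)C)[C@@]1(OC(C)=C)[C@@H](OC(C)=O)C=C[C@H]1OC(C)=O
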